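**Retrosynthetic overview**

- The route rests on the 1,4-relationship of C1 (aroyl-bearing) and C4 across the C2–C3 unit of the cyclohexene. A C(=O)–O bridge from C1 to C4 turns the carbocycle C1–C6 into the adduct of a 2-pyrone (C1–C2–C3–C4 plus the bridge) with styrene (C5–C6).
- The chromene pyran ring is made last, from the 2,6-dihydroxy-4-methoxyphenyl ketone and 3-methylbut-2-enal. The aryl ketone comes from the C1 aldehyde and a 2-lithiated bis-MOM 5-methoxyresorcinol.
- The prenyl group comes from a C2–CH2CHO unit and an isopropylidene ylide. That unit and the C3=C4 alkene come from a Johnson–Claisen shift of the C4 allylic alcohol, whose oxygen is cis to the C1 carbon.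
- The bridged lactone comes from 3,5-dibromo-2-pyrone and styrene by [4+2] cycloaddition. The bridgehead Br becomes C1–H, the vinyl Br becomes C3–Me, and a lipase resolution of the allylic alcohol fixes the absolute configuration.
- Ring order: the carbocycle (step 2, as a 2-oxabicyclo[2.2.2]octenone), then the pyran ring of the chromene (step 18). Both benzene rings are bought.

Key step: step 2

Assumption: the lipase is taken to acetylate the (1R)-carbinol of racemic 8 (Kazlauskas rule, bromoalkene carbon as the large group), to be checked by Mosher analysis; if the sense is opposite, the recovered alcohol is 10 and step 7 falls away. Compounds 5–8 are racemic and their SMILES show the enantiomer that is carried on. Ring atoms are numbered as in the target cyclohexene (C1 aroyl-bearing, C2 prenyl, C3(Me)=C4, C5, C6 phenyl).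

**Route**

Step 1
Reactants: 1 coumalic acid
Product: 3 3,5-dibromo-2H-pyran-2-one, via 5-bromo-2H-pyran-2-one 2 (not isolated)
Conditions: NBS (2.5 equiv), LiOAc, MeCN/H2O 9:1, rt
Reagents that add atoms: N-bromosuccinimide, O=C1CCC(=O)N1Br
Why: Known brominative decarboxylation of coumalic acid (ipso-bromination at C5 with loss of CO2), followed by addition–elimination bromination of the 5-bromopyrone at C3 by the second equivalent of NBS.

Step 2
Reactants: 3 3,5-dibromo-2H-pyran-2-one; 4 styrene
Product: 5 rac-(1R,4R,8S)-4,6-dibromo-8-phenyl-2-oxabicyclo[2.2.2]oct-5-en-3-one (phenyl endo, anti to the lactone bridge)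
Conditions: styrene (5 equiv), BHT (cat.), toluene, 100 °C, sealed tube
Reagents that add atoms: none
Why: Concerted, asynchronous [4+2] cycloaddition with the pyrone C3=C4–C5=C6 unit as diene: the styrene CH2 bonds ahead to the electrophilic pyrone C6 and the benzylic carbon to C3, where the developing charge is stabilised by the carbonyl and bromine, so phenyl ends up next to the C–Br bridgehead (target C6 next to C1). The closest known reaction is the thermal Diels–Alder reaction of 3,5-dibromo-2-pyrone with styrenes and other monosubstituted alkenes, which gives endo bicyclic lactones. The cyclohexene ring is closed by intermolecular [4+2] cycloaddition, suprafacial on both partners, forming C1–C6 and C4–C5 and leaving the lactone as a two-atom bridge. The two bridgeheads (C1, C4) are fixed relative to each other by the bridge, and C6 is set by the endo transition state, which places phenyl under the diene and therefore trans to the C1 carbonyl. The step needs regio- and endo-selectivity; the polarisation of the dibromopyrone secures the first, secondary overlap with the aryl ring and avoidance of the lactone bridge the second, and any exo isomer is removed by chromatography. The product is racemic, and the moderate temperature keeps the adduct from losing CO2.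

Step 3
Reactants: 5 dibromo bicyclic lactone
Product: 6 rac-(1R,4S,8R)-6-bromo-8-phenyl-2-oxabicyclo[2.2.2]oct-5-en-3-one
Conditions: Bu3SnH (1.05 equiv, slow addition), AIBN (cat.), benzene, 80 °C
Reagents that add atoms: none
Why: Tin hydride radical dehalogenation; the tertiary bridgehead C–Br next to the lactone carbonyl is abstracted far faster than the vinylic C–Br, and the bridgehead radical can only take up hydrogen with retention.

Step 4
Reactants: 6 bromoalkenyl lactone
Product: 7 rac-(1R,4S,5R)-2-bromo-4-(hydroxymethyl)-5-phenylcyclohex-2-en-1-ol (cis-1,4 diol, phenyl trans to CH2OH)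
Conditions: LiAlH4, THF, 0 °C; Fieser work-up
Reagents that add atoms: none
Why: Hydride reduction of the lactone cleaves the acyl C–O bond only, so both carbinol-bearing stereocentres keep their configuration, and the vinyl bromide is inert at 0 °C.

Step 5
Reactants: 7 bromo diol
Product: 8 rac-(1R,4S,5R)-2-bromo-4-{[(tert-butyldimethylsilyl)oxy]methyl}-5-phenylcyclohex-2-en-1-ol
Conditions: TBSCl (1.05 equiv), imidazole, CH2Cl2, 0 °C
Reagents that add atoms: tert-butyldimethylsilyl chloride, CC(C)(C)[Si](C)(C)Cl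
Why: Silylation of the primary hydroxyl is much faster than that of the secondary allylic hydroxyl flanked by the bromoalkene.

Step 6
Reactants: 8 racemic silyl ether alcohol
Product: 9 (1R,4S,5R)-2-bromo-4-{[(tert-butyldimethylsilyl)oxy]methyl}-5-phenylcyclohex-2-en-1-yl acetate
Conditions: Amano lipase PS (immobilised), vinyl acetate (5 equiv), MTBE, 30 °C, stopped near half conversion
Reagents that add atoms: vinyl acetate, C=COC(C)=O
Why: Lipase-catalysed kinetic resolution by irreversible transesterification, in which the (1R)-carbinol should be acetylated (Kazlauskas rule) and the slow (1S,4R,5S)-alcohol is removed by chromatography, fixing the absolute configuration of the ring stereocentres.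

Step 7
Reactants: 9 acetate
Product: 10 (1R,4S,5R)-2-bromo-4-{[(tert-butyldimethylsilyl)oxy]methyl}-5-phenylcyclohex-2-en-1-ol (single enantiomer)
Conditions: K2CO3 (cat.), MeOH, rt
Reagents that add atoms: none
Why: Base-catalysed transesterification (methanolysis) of the acetate, which does not touch the carbinol stereocentre or the silyl ether.

Step 8
Reactants: 10 bromo allylic alcohol
Product: 11 (1R,4R,5R)-4-{[(tert-butyldimethylsilyl)oxy]methyl}-2-methyl-5-phenylcyclohex-2-en-1-ol
Conditions: MeB(OH)2 (3 equiv), Pd(dppf)Cl2 (5 mol%), K2CO3, dioxane/H2O 10:1, 90 °C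
Reagents that add atoms: methylboronic acid, CB(O)O
Why: Suzuki–Miyaura coupling of the alkenyl bromide installs the C3 methyl; it is placed after lactone opening so that Pd(0) meets a free allylic alcohol and not an ionisable allylic ester or an α-bromo lactone.

Step 9
Reactants: 11 methyl allylic alcohol
Product: 14 ethyl 2-[(1S,5R,6R)-6-{[(tert-butyldimethylsilyl)oxy]methyl}-2-methyl-5-phenylcyclohex-2-en-1-yl]acetate, via mixed orthoester 12 (not isolated), via ketene acetal 13 (not isolated)
Conditions: MeC(OEt)3 (excess), EtCO2H (cat.), 140 °C, EtOH distilled off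
Reagents that add atoms: triethyl orthoacetate, CCOC(C)(OCC)OCC
Why: Johnson–Claisen rearrangement, in which the suprafacial [3,3] shift of the ketene acetal delivers the acetate carbon to C2 on the face that carried the C4–O bond, hence cis to the C1 CH2OTBS group, and moves the alkene to C3=C4.

Step 10
Reactants: 14 ethyl ester
Product: 15 2-[(1S,5R,6R)-6-{[(tert-butyldimethylsilyl)oxy]methyl}-2-methyl-5-phenylcyclohex-2-en-1-yl]acetaldehyde
Conditions: DIBAL-H (1.1 equiv), CH2Cl2, −78 °C; Rochelle salt work-up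
Reagents that add atoms: none
Why: Partial reduction of the ester by DIBAL-H stops at the tetrahedral aluminium hemiacetal at −78 °C, which gives the aldehyde on work-up.

Step 11
Reactants: 15 aldehyde
Product: 16 tert-butyldimethyl{[(1R,2S,6R)-3-methyl-2-(3-methylbut-2-en-1-yl)-6-phenylcyclohex-3-en-1-yl]methoxy}silane
Conditions: i-PrPPh3I, n-BuLi, THF, 0 °C; then 15, −78 °C to rt
Reagents that add atoms: isopropyltriphenylphosphonium iodide, CC(C)[P+](c1ccccc1)(c1ccccc1)c1ccccc1.[I-]
Why: Wittig olefination with the non-stabilised isopropylidene ylide gives the trisubstituted prenyl alkene, which has no E/Z issue.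

Step 12
Reactants: 16 silyl ether
Product: 17 [(1R,2S,6R)-3-methyl-2-(3-methylbut-2-en-1-yl)-6-phenylcyclohex-3-en-1-yl]methanol
Conditions: TBAF, THF, rt
Reagents that add atoms: none
Why: Fluoride-driven desilylation of the primary TBS ether, to which the alkenes are inert.

Step 13
Reactants: 17 primary alcohol
Product: 18 (1R,2S,6R)-3-methyl-2-(3-methylbut-2-en-1-yl)-6-phenylcyclohex-3-ene-1-carbaldehyde
Conditions: Dess–Martin periodinane, CH2Cl2, 0 °C to rt
Reagents that add atoms: none
Why: Dess–Martin oxidation is near-neutral and should give the aldehyde without epimerising C1.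

Step 14
Reactants: 19 5-methoxyresorcinol
Product: 20 1-methoxy-3,5-bis(methoxymethoxy)benzene
Conditions: MOMCl (2.5 equiv), i-Pr2NEt, CH2Cl2, 0 °C to rt
Reagents that add atoms: chloromethyl methyl ether, COCCl
Why: O-alkylation of both phenols with MOMCl and Hünig's base gives the bis-acetal, which both protects and directs the lithiation.

Step 15
Reactants: 20 bis-MOM arene; 18 aldehyde
Product: 22 [4-methoxy-2,6-bis(methoxymethoxy)phenyl][(1R,2S,6R)-3-methyl-2-(3-methylbut-2-en-1-yl)-6-phenylcyclohex-3-en-1-yl]methanol (both carbinol epimers), via aryllithium 21 (not isolated)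
Conditions: 20, n-BuLi, THF, 0 °C; then 18, −78 °C; NH4Cl (aq)
Reagents that add atoms: none
Why: Directed ortho-lithiation at the carbon between the two MOM-oxy groups, then 1,2-addition of the aryllithium to the aldehyde at −78 °C; the new carbinol centre is erased in the next step.

Step 16
Reactants: 22 carbinol
Product: 23 [4-methoxy-2,6-bis(methoxymethoxy)phenyl][(1R,2S,6R)-3-methyl-2-(3-methylbut-2-en-1-yl)-6-phenylcyclohex-3-en-1-yl]methanone
Conditions: Dess–Martin periodinane, CH2Cl2, rt
Reagents that add atoms: none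
Why: Dess–Martin oxidation of the benzylic alcohol gives the aryl ketone under conditions that leave the MOM ethers and alkenes alone.

Step 17
Reactants: 23 bis-MOM ketone
Product: 24 (2,6-dihydroxy-4-methoxyphenyl)[(1R,2S,6R)-3-methyl-2-(3-methylbut-2-en-1-yl)-6-phenylcyclohex-3-en-1-yl]methanone
Conditions: HCl (cat.), MeOH, 40 °C
Reagents that add atoms: none
Why: Acid-catalysed acetal exchange with methanol removes both MOM groups under conditions mild enough to spare the trisubstituted alkenes and the C1 centre.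

Step 18
Reactants: 24 dihydroxy ketone; 25 3-methylbut-2-enal
Product: 27 (7-hydroxy-5-methoxy-2,2-dimethyl-2H-chromen-8-yl)[(1R,2S,6R)-3-methyl-2-(3-methylbut-2-en-1-yl)-6-phenylcyclohex-3-en-1-yl]methanone, via dienone 26 (not isolated)
Conditions: 25 (1.1 equiv), ethylenediammonium diacetate (20 mol%), toluene, 110 °C
Reagents that add atoms: none
Why: Amine-salt-catalysed chromenylation: Knoevenagel-type C-alkylation at the ring carbon between OH and OMe (the two such positions are equivalent by symmetry), dehydration to the dienone and oxa-6π electrocyclisation close the pyran ring; the remaining hydroxyl is chelated to the ketone and should react more slowly, so one equivalent of enal should stop at the mono-chromene.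

**Compound list**

1 | coumalic acid (2-oxo-2H-pyran-5-carboxylic acid) | O=C(O)C1=COC(=O)C=C1 | starting material
2 | 5-bromo-2H-pyran-2-one | O=C1C=CC(Br)=CO1 | intermediate
3 | 3,5-dibromo-2H-pyran-2-one | O=C1OC=C(Br)C=C1Br | intermediate
4 | styrene | C=Cc1ccccc1 | starting material
5 | rac-(1R,4R,8S)-4,6-dibromo-8-phenyl-2-oxabicyclo[2.2.2]oct-5-en-3-one | O=C1O[C@@H]2C[C@@H](c3ccccc3)[C@@]1(Br)C=C2Br | intermediate
6 | rac-(1R,4S,8R)-6-bromo-8-phenyl-2-oxabicyclo[2.2.2]oct-5-en-3-one | O=C1O[C@@H]2C[C@@H](c3ccccc3)[C@H]1C=C2Br | intermediate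
7 | rac-(1R,4S,5R)-2-bromo-4-(hydroxymethyl)-5-phenylcyclohex-2-en-1-ol | OC[C@@H]1C=C(Br)[C@H](O)C[C@H]1c1ccccc1 | intermediate
8 | rac-(1R,4S,5R)-2-bromo-4-{[(tert-butyldimethylsilyl)oxy]methyl}-5-phenylcyclohex-2-en-1-ol | CC(C)(C)[Si](C)(C)OC[C@@H]1C=C(Br)[C@H](O)C[C@H]1c1ccccc1 | intermediate
9 | (1R,4S,5R)-2-bromo-4-{[(tert-butyldimethylsilyl)oxy]methyl}-5-phenylcyclohex-2-en-1-yl acetate | CC(C)(C)[Si](C)(C)OC[C@@H]1C=C(Br)[C@H](OC(C)=O)C[C@H]1c1ccccc1 | intermediate
10 | (1R,4S,5R)-2-bromo-4-{[(tert-butyldimethylsilyl)oxy]methyl}-5-phenylcyclohex-2-en-1-ol, single enantiomer | CC(C)(C)[Si](C)(C)OC[C@@H]1C=C(Br)[C@H](O)C[C@H]1c1ccccc1 | intermediate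
11 | (1R,4R,5R)-4-{[(tert-butyldimethylsilyl)oxy]methyl}-2-methyl-5-phenylcyclohex-2-en-1-ol | CC(C)(C)[Si](C)(C)OC[C@@H]1C=C(C)[C@H](O)C[C@H]1c1ccccc1 | intermediate
12 | mixed orthoester of 11 (1,1-diethoxyethyl ether at the ring carbinol oxygen) | CC(C)(C)[Si](C)(C)OC[C@@H]1C=C(C)[C@H](OC(C)(OCC)OCC)C[C@H]1c1ccccc1 | intermediate
13 | ketene acetal of 11 (1-ethoxyvinyl ether at the ring carbinol oxygen) | CC(C)(C)[Si](C)(C)OC[C@@H]1C=C(C)[C@H](OC(=C)OCC)C[C@H]1c1ccccc1 | intermediate
14 | ethyl 2-[(1S,5R,6R)-6-{[(tert-butyldimethylsilyl)oxy]methyl}-2-methyl-5-phenylcyclohex-2-en-1-yl]acetate | CC(C)(C)[Si](C)(C)OC[C@@H]1[C@H](CC(=O)OCC)C(C)=CC[C@H]1c1ccccc1 | intermediate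
15 | 2-[(1S,5R,6R)-6-{[(tert-butyldimethylsilyl)oxy]methyl}-2-methyl-5-phenylcyclohex-2-en-1-yl]acetaldehyde | CC(C)(C)[Si](C)(C)OC[C@@H]1[C@H](CC=O)C(C)=CC[C@H]1c1ccccc1 | intermediate
16 | tert-butyldimethyl{[(1R,2S,6R)-3-methyl-2-(3-methylbut-2-en-1-yl)-6-phenylcyclohex-3-en-1-yl]methoxy}silane | CC(C)(C)[Si](C)(C)OC[C@@H]1[C@H](CC=C(C)C)C(C)=CC[C@H]1c1ccccc1 | intermediate
17 | [(1R,2S,6R)-3-methyl-2-(3-methylbut-2-en-1-yl)-6-phenylcyclohex-3-en-1-yl]methanol | OC[C@@H]1[C@H](CC=C(C)C)C(C)=CC[C@H]1c1ccccc1 | intermediate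
18 | (1R,2S,6R)-3-methyl-2-(3-methylbut-2-en-1-yl)-6-phenylcyclohex-3-ene-1-carbaldehyde | O=C[C@@H]1[C@H](CC=C(C)C)C(C)=CC[C@H]1c1ccccc1 | intermediate
19 | 5-methoxyresorcinol | COc1cc(O)cc(O)c1 | starting material
20 | 1-methoxy-3,5-bis(methoxymethoxy)benzene | COCOc1cc(OC)cc(OCOC)c1 | intermediate
21 | [4-methoxy-2,6-bis(methoxymethoxy)phenyl]lithium | [Li]c1c(OCOC)cc(OC)cc1OCOC | intermediate
22 | [4-methoxy-2,6-bis(methoxymethoxy)phenyl][(1R,2S,6R)-3-methyl-2-(3-methylbut-2-en-1-yl)-6-phenylcyclohex-3-en-1-yl]methanol, both carbinol epimers | COCOc1cc(OC)cc(OCOC)c1C(O)[C@@H]1[C@H](CC=C(C)C)C(C)=CC[C@H]1c1ccccc1 | intermediate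
23 | [4-methoxy-2,6-bis(methoxymethoxy)phenyl][(1R,2S,6R)-3-methyl-2-(3-methylbut-2-en-1-yl)-6-phenylcyclohex-3-en-1-yl]methanone | COCOc1cc(OC)cc(OCOC)c1C(=O)[C@@H]1[C@H](CC=C(C)C)C(C)=CC[C@H]1c1ccccc1 | intermediate
24 | (2,6-dihydroxy-4-methoxyphenyl)[(1R,2S,6R)-3-methyl-2-(3-methylbut-2-en-1-yl)-6-phenylcyclohex-3-en-1-yl]methanone | COc1cc(O)c(C(=O)[C@@H]2[C@H](CC=C(C)C)C(C)=CC[C@H]2c2ccccc2)c(O)c1 | intermediate
25 | 3-methylbut-2-enal | CC(C)=CC=O | starting material
26 | dienone (ortho-quinone methide) from 24 and 25, 3-methylbut-2-enylidene group on the ring carbon between C=O and C–OMe | COC1=CC(O)=C(C(=O)[C@@H]2[C@H](CC=C(C)C)C(C)=CC[C@H]2c2ccccc2)C(=O)C1=CC=C(C)C | intermediate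
27 | (7-hydroxy-5-methoxy-2,2-dimethyl-2H-chromen-8-yl)[(1R,2S,6R)-3-methyl-2-(3-methylbut-2-en-1-yl)-6-phenylcyclohex-3-en-1-yl]methanone | COc1cc(O)c(C(=O)[C@@H]2[C@H](CC=C(C)C)C(C)=CC[C@H]2c2ccccc2)c2c1C=CC(C)(C)O2 | target

**Step count**

Total steps: 18. Longest linear sequence: 17 steps (steps 1–13 and 15–18); step 14 is the one-step arene branch.

**Steps most likely to fail**

Step 6. The enzyme may discriminate poorly between the enantiomers of this crowded, remotely substituted cyclohexenol, or acylate too slowly, so that the material carried on is not enantiopure. Fallback: setting out from racemic 8, the alcohol is esterified with (S)-2-methoxy-2-phenylacetic acid (EDC, DMAP, CH2Cl2, 0 °C). This gives two diastereomers, the (1R,4S,5R)-carbinol (S)-O-methylmandelate F1 and the (1S,4R,5S)-carbinol (S)-O-methylmandelate F2, which are separated by chromatography or crystallisation; their NMR shift differences also allow the carbinol configuration to be assigned. Methanolysis of F1 (K2CO3, MeOH) comes back to the route at 10.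

Step 9. Acid-promoted ionisation and elimination of the allylic orthoester to a diene, and partial cleavage of the silyl ether, may outrun a rearrangement that is slowed by the neighbouring C1 substituent. Fallback: setting out from 11, acetylation (Ac2O, DMAP, pyridine) gives the allylic acetate F3. LiHMDS with TMSCl/Et3N in THF at −78 °C forms the trimethylsilyl ketene acetal F4, which on warming to 60 °C undergoes Ireland–Claisen rearrangement to the trimethylsilyl ester F5. Aqueous work-up hydrolyses it to the carboxylic acid F6, and O-ethylation (EtI, K2CO3, DMF) comes back to the route at 14.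

Step 18. The condensation may stall on the hydrogen-bonded phenol, a second annulation may occur on the remaining hydroxyl, and prolonged heating with the amine salt may epimerise C1. Fallback: setting out from 24, copper-catalysed O-alkylation of one phenol with 3-chloro-3-methylbut-1-yne (CuCl2 cat., DBU, MeCN, 0 °C) gives the mono(1,1-dimethylpropargyl) aryl ether F7. Heating in o-xylene at 140 °C brings about aromatic propargyl Claisen rearrangement and tautomerisation to the ortho-allenylphenol F8. Its [1,5]-hydrogen shift gives the same dienone 26, and electrocyclisation comes back to the route at 27.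

**Further compounds**

F1 | step 6 | (1R,4S,5R)-2-bromo-4-{[(tert-butyldimethylsilyl)oxy]methyl}-5-phenylcyclohex-2-en-1-yl (S)-2-methoxy-2-phenylacetate | CC(C)(C)[Si](C)(C)OC[C@@H]1C=C(Br)[C@H](OC(=O)[C@@H](OC)c2ccccc2)C[C@H]1c1ccccc1
F2 | step 6 | (1S,4R,5S)-2-bromo-4-{[(tert-butyldimethylsilyl)oxy]methyl}-5-phenylcyclohex-2-en-1-yl (S)-2-methoxy-2-phenylacetate | CC(C)(C)[Si](C)(C)OC[C@H]1C=C(Br)[C@@H](OC(=O)[C@@H](OC)c2ccccc2)C[C@@H]1c1ccccc1
F3 | step 9 | (1R,4R,5R)-4-{[(tert-butyldimethylsilyl)oxy]methyl}-2-methyl-5-phenylcyclohex-2-en-1-yl acetate | CC(C)(C)[Si](C)(C)OC[C@@H]1C=C(C)[C@H](OC(C)=O)C[C@H]1c1ccccc1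
F4 | step 9 | trimethylsilyl ketene acetal of F3 | CC(C)(C)[Si](C)(C)OC[C@@H]1C=C(C)[C@H](OC(=C)O[Si](C)(C)C)C[C@H]1c1ccccc1
F5 | step 9 | trimethylsilyl 2-[(1S,5R,6R)-6-{[(tert-butyldimethylsilyl)oxy]methyl}-2-methyl-5-phenylcyclohex-2-en-1-yl]acetate | CC(C)(C)[Si](C)(C)OC[C@@H]1[C@H](CC(=O)O[Si](C)(C)C)C(C)=CC[C@H]1c1ccccc1
F6 | step 9 | 2-[(1S,5R,6R)-6-{[(tert-butyldimethylsilyl)oxy]methyl}-2-methyl-5-phenylcyclohex-2-en-1-yl]acetic acid | CC(C)(C)[Si](C)(C)OC[C@@H]1[C@H](CC(=O)O)C(C)=CC[C@H]1c1ccccc1
F7 | step 18 | {2-hydroxy-4-methoxy-6-[(2-methylbut-3-yn-2-yl)oxy]phenyl}[(1R,2S,6R)-3-methyl-2-(3-methylbut-2-en-1-yl)-6-phenylcyclohex-3-en-1-yl]methanone | C#CC(C)(C)Oc1cc(OC)cc(O)c1C(=O)[C@@H]1[C@H](CC=C(C)C)C(C)=CC[C@H]1c1ccccc1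
F8 | step 18 | [2,6-dihydroxy-4-methoxy-3-(3-methylbuta-1,2-dien-1-yl)phenyl][(1R,2S,6R)-3-methyl-2-(3-methylbut-2-en-1-yl)-6-phenylcyclohex-3-en-1-yl]methanone | COc1cc(O)c(C(=O)[C@@H]2[C@H](CC=C(C)C)C(C)=CC[C@H]2c2ccccc2)c(O)c1C=C=C(C)C
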